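One portion of partner cannot be spent twice, once on the impurity and again on the target. I reckoned the four new flasks from that.

common to all: starting material 0.050 M; catalyst 50 µM

| flask | partner | protic impurity | remark | time |
|---|---|---|---|---|
| maple | 0.045 M | 0.0023 M | run made earlier |  |
| elm | 0.045 M | 0.019 M | run made earlier |  |
| alder | 0.045 M | 0.093 M | run made earlier |  |
| violet | 0.0450 M | 0.00300 M |  | 20 h |
| grey | 0.0450 M | 0.0100 M |  | 20 h |
| ochre | 0.0450 M | 0.0300 M |  | 20 h |
| teal | 0.0450 M | 0.100 M |  | 20 h |

| run | time / h | target / % | starting material / % |
|---|---|---|---|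
| maple | 0.833 | 27.8 | 4.7 |
| maple | 2.50 | 58.3 | 0.2 |
| maple | 5.00 | 71.7 | 0 |
| maple | 8.00 | 77.2 | 0.4 |
| maple | 10.0 | 80.7 | 0.3 |
| elm | 0.833 | 20.1 | 4.6 |
| elm | 1.50 | 31.4 | 0.8 |
| elm | 3.00 | 43.1 | 0 |
| elm | 5.00 | 48.8 | 0 |
| elm | 10.0 | 51.7 | 0 |
| alder | 0.833 | 2.3 | 5.8 |
| alder | 1.50 | 2.4 | 1.1 |
| alder | 3.00 | 2.3 | 0 |
| alder | 5.00 | 2.1 | 1.3 |
| alder | 10.0 | 1.9 | 0 |

(standard deviation of a reading: 0.5 percentage points)

- "hardly changes" means that all values lie within two and a half points (for a concentration: within two and a half percent of the largest)

1. amount of target at the end, in percent of the starting material charged for violet, grey, ochre, teal, in this order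
2. how the row runs (falls all the way / hardly changes / rises, then falls / falls, then rises / rises all the way)

1. The first instants. Starting material fell fast. At 0.833 h it read 4.7 %, 4.6 % and 5.8 % in maple, elm and alder. The impurity charge differed 40.4-fold between maple and alder, yet these readings lay within 1.2 percentage points. I read this step as blind to the impurity.

2. The middle. In elm at 3.00 h, starting material read 0 % and target 43.1 %, and target still rose afterwards. So I took the rest of the charge to be an intermediate waiting for partner. Meanwhile I supposed the impurity was consuming partner, one for one.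

3. The end. Elm read 48.8 % at 5.00 h and 51.7 % at 10.0 h. On my supposition partner was the limiting reagent there, and the impurity took its share of it.

4. The rule. For grey the partner budget was 70.0 %: the partner charge minus the impurity charge, as a share of the starting material charged. The same sum gave 52.0 % for elm, from charges alone, against its reading of 51.7 % at 10.0 h.

5. My row. Violet had a budget of 84.0 % and ochre 30.0 %. In teal the impurity charge exceeded the partner charge, so its budget was empty. Alder was overdrawn too, yet it read 2.4 % at 1.50 h and stayed flat. I counted that as target made while partner was still going, and took about 1.9 % for teal.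

6. The forecast gave 83 %, 68 %, 35 % and 1.6 %, a row that falls all the way, since “the data show monotonic decline”, and its ochre value stood above my ochre figure.

7. The flasks gave 83.0 %, 69.9 %, 30.9 % and 1.80 %, a row that falls all the way.

    partner + protic impurity → quenched reagent (k = 0.0400 M⁻¹ s⁻¹)
    partner + catalyst + intermediate → catalyst + target (k = 95.0 M⁻² s⁻¹)
    starting material + catalyst → catalyst + intermediate (k = 20.0 M⁻¹ s⁻¹)

At 20.0 h grey held 30.1 % as intermediate, with 0.15 % of its own partner charge left. The share its budget leaves unpaid is 30.0 %. The same sum for the maple run gives 85.4 %, and its reading at 10.0 h stood at 80.7 %.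

The readings are calculated on assumed constants.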